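**Retrosynthetic overview**
1. Target 26 ⇐ desilylation ⇐ equatorial methyl addition to the ring‑B ketone 24, which sets the tertiary carbinol.
2. 24 ⇐ one Lewis‑acid cascade on the bis‑epoxy (Z)‑silyl enol ether 22: the oxepane C–O bond forms first, then the ring‑B C–C bond; the cyclohexene ring is carried in ready‑made.
3. 22 ⇐ key union inside the CH2–CH2 linker: acylsilane 19 + vinyllithium → Brook rearrangement → siloxyallyl anion (a ketone β‑carbanion, i.e. a homoenolate) + allylic bromide 12.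
4. 12 ⇐ 3‑methylcyclohexenone: Cu‑catalysed asymmetric conjugate addition/Mannich trapping, proline aminoxylation, MeLi addition, allylic transposition to the bromide.
5. 19 ⇐ geranyl bromide + N‑acetylmorpholine, Shi bis‑epoxidation, silyllithium acyl substitution.

Assumption: vinyllithium, PhMe2SiLi, MeLi, MeMgBr and LiN(iPr)2 are used as pre‑formed titrated solutions, and epimer mixtures at centres that are destroyed later (C‑2 of 5–9, C‑1 of 11, the carbinol carbon of 20) are carried on unseparated.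

**Route**

Step 1
Reactants: 1 3-methylcyclohex-2-en-1-one; 2 5-bromo-2-methylpent-2-ene
Product: 5 (3S)-2-[(dimethylamino)methyl]-3-methyl-3-(4-methylpent-3-en-1-yl)cyclohexan-1-one as a C-2 epimer mixture, via homoprenylmagnesium bromide 3 (not isolated), via bromomagnesium enolate 4 (not isolated)
Conditions: Mg, Et2O, rt; then 1, Cu(OTf)2 (3 mol %), chiral C2-symmetric 4,5-diphenylimidazolinium chloride (NHC precursor, 4 mol %, enantiomer giving the 3S ketone), Et2O, 0 °C; then Me2N=CH2+ I−, THF, −20 °C → rt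
Reagents that add atoms: N,N-dimethylmethyleneiminium iodide (Eschenmoser's salt), C=[N+](C)C.[I-]
Why: Copper–NHC-catalysed asymmetric conjugate addition of the Grignard reagent to the β-methyl enone sets the quaternary carbon by catalyst control of the enone face, and the regiodefined magnesium enolate is trapped in a Mannich reaction on the carbon next to the new quaternary centre.

Step 2
Reactants: 5 Mannich base
Product: 7 (3R,6S)-2-[(dimethylamino)methyl]-6-hydroxy-3-methyl-3-(4-methylpent-3-en-1-yl)cyclohexan-1-one, via anilinooxy ketone 6 (not isolated)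
Conditions: D-proline (20 mol %), PhNO (slow addition), CHCl3, 4 °C; then CuSO4·5H2O (30 mol %), MeOH, 0 °C
Reagents that add atoms: nitrosobenzene, O=Nc1ccccc1
Why: Proline enamine catalysis (α-aminoxylation, O-selective nitroso aldol) engages only the unsubstituted α-CH2, and D-proline delivers the 6S C–O bond under catalyst control irrespective of the remote quaternary centre; Cu-catalysed N–O cleavage then frees the alcohol (the change of the C-3 descriptor from S to R is only a priority change).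

Step 3
Reactants: 7 hydroxy ketone
Product: 8 (3R,6S)-6-[(tert-butyldimethylsilyl)oxy]-2-[(dimethylamino)methyl]-3-methyl-3-(4-methylpent-3-en-1-yl)cyclohexan-1-one
Conditions: TBSOTf, 2,6-lutidine, CH2Cl2, −78 → 0 °C
Reagents that add atoms: tert-butyldimethylsilyl triflate, CC(C)(C)[Si](C)(C)OS(=O)(=O)C(F)(F)F
Why: Standard silylation of a secondary alcohol under non-epimerising conditions protects the carbinol for the organolithium and bromination steps.

Step 4
Reactants: 8 silyl ether Mannich base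
Product: 10 (3R,6S)-6-[(tert-butyldimethylsilyl)oxy]-3-methyl-2-methylidene-3-(4-methylpent-3-en-1-yl)cyclohexan-1-one, via trimethylammonium iodide 9 (not isolated)
Conditions: MeI, MeCN, rt; then NaHCO3 (aq), CH2Cl2, rt
Reagents that add atoms: none
Why: Quaternisation and E1cB (Hofmann-type) elimination of the β-ammonium ketone gives the α-methylene ketone; NaHCO3 is too weak to enolise toward the silyloxy-bearing carbon, so C-6 is not epimerised.

Step 5
Reactants: 10 α-methylene ketone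
Product: 11 (3R,6S)-6-[(tert-butyldimethylsilyl)oxy]-1,3-dimethyl-2-methylidene-3-(4-methylpent-3-en-1-yl)cyclohexan-1-ol as a C-1 epimer mixture
Conditions: MeLi, CeCl3, THF, −78 °C
Reagents that add atoms: methyllithium, [Li]C
Why: Organocerium-type 1,2-addition to the hindered, enolisable enone gives the tertiary allylic alcohol; the new carbinol centre becomes sp2 in the next step, so its configuration is irrelevant.

Step 6
Reactants: 11 tertiary allylic alcohol
Product: 12 tert-butyl{[(1S,4R)-3-(bromomethyl)-2,4-dimethyl-4-(4-methylpent-3-en-1-yl)cyclohex-2-en-1-yl]oxy}dimethylsilane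
Conditions: PBr3 (0.4 equiv), pyridine (cat.), Et2O, −30 → 0 °C
Reagents that add atoms: phosphorus tribromide, BrP(Br)Br
Why: SN2′ bromination with allylic transposition (as in linalool → geranyl bromide) moves the alkene into the ring as the tetrasubstituted olefin and leaves the primary allylic bromide; neither stereocentre is touched.

Step 7
Reactants: 13 N-acetylmorpholine; 14 geranyl bromide
Product: 16 (4E)-5,9-dimethyl-1-(morpholin-4-yl)deca-4,8-dien-1-one, via amide lithium enolate 15 (not isolated)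
Conditions: LiN(iPr)2, THF, −78 °C; then 14, −78 → 0 °C
Reagents that add atoms: none
Why: SN2 alkylation of an amide enolate with a primary allylic bromide proceeds without loss of the E geometry.

Step 8
Reactants: 16 dienyl amide
Product: 17 3-[(2R,3R)-3-{2-[(2R)-3,3-dimethyloxiran-2-yl]ethyl}-3-methyloxiran-2-yl]-1-(morpholin-4-yl)propan-1-one
Conditions: D-fructose-derived Shi ketone (2 × 30 mol %), KHSO5 (as 2KHSO5·KHSO4·K2SO4), K2CO3, Bu4NHSO4, Na2B4O7 buffer, MeCN–dimethoxymethane–H2O, 0 °C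
Reagents that add atoms: potassium peroxymonosulfate, [K+].[O-]S(=O)(=O)OO
Why: Shi asymmetric epoxidation (chiral dioxirane, spiro transition state) converts both E-trisubstituted alkenes into R,R-type epoxides under reagent control, setting the three epoxide stereocentres that become three ring stereocentres of the target.

Step 9
Reactants: 17 bis-epoxy morpholine amide
Product: 19 1-[dimethyl(phenyl)silyl]-3-[(2R,3R)-3-{2-[(2R)-3,3-dimethyloxiran-2-yl]ethyl}-3-methyloxiran-2-yl]propan-1-one, via lithium hemiaminal 18 (not isolated)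
Conditions: PhMe2SiLi (1.1 equiv), THF, −78 °C, 20 min; then NH4Cl (aq)
Reagents that add atoms: dimethylphenylsilyllithium, [Li][Si](C)(C)c1ccccc1
Why: Acyl substitution of a morpholine amide by a silyl anion stops at the stable tetrahedral adduct and gives the acylsilane on work-up; at −78 °C the amide outcompetes the hindered trisubstituted epoxides.

Step 10
Reactants: 19 bis-epoxy acylsilane; 12 allylic bromide
Product: 22 tert-butyl{[(1S,4R)-3-[(3Z)-4-{[dimethyl(phenyl)silyl]oxy}-6-[(2R,3R)-3-{2-[(2R)-3,3-dimethyloxiran-2-yl]ethyl}-3-methyloxiran-2-yl]hex-3-en-1-yl]-2,4-dimethyl-4-(4-methylpent-3-en-1-yl)cyclohex-2-en-1-yl]oxy}dimethylsilane, via silyl carbinol lithium alkoxide 20 (not isolated), via siloxyallyllithium 21 (not isolated)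
Conditions: vinyllithium (1.05 equiv), THF, −78 → −45 °C; then 12, −78 → −20 °C; NaHCO3 work-up, used crude
Reagents that add atoms: vinyllithium, [Li]C=C
Why: 1,2-Addition to the acylsilane and [1,2]-Brook rearrangement give a siloxyallyl anion, a ketone homoenolate equivalent whose γ-carbon (the β-carbon of the future ketone, normally a Michael-acceptor position) is alkylated by the allylic bromide in SN2 fashion; this joins the two halves and delivers the regiodefined Z silyl enol ether, and no stereocentre is made.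

Step 11
Reactants: 22 bis-epoxy silyl enol ether
Product: 24 (3R,5aR,6R,9aR)-6-{2-[(3S,6R)-3-[(tert-butyldimethylsilyl)oxy]-2,6-dimethyl-6-(4-methylpent-3-en-1-yl)cyclohex-1-en-1-yl]ethyl}-3-hydroxy-2,2,5a-trimethyloctahydro-1-benzoxepin-7(2H)-one, via trimethylsilyl ether ketone 23 (not isolated)
Conditions: Me3SiOTf (1.2 equiv), 2,6-di-tert-butyl-4-methylpyridine, CH2Cl2, −78 °C; then K2CO3, MeOH, 0 °C → rt
Reagents that add atoms: none
Why: Epoxide-opening oxa-/carbacyclisation cascade: the inner epoxide oxygen opens the silyl-activated terminal epoxide at its tertiary carbon (retention at both CH–O carbons), and the enol ether carbon attacks the methyl-bearing carbon of the resulting epoxonium with inversion through a chair, giving the trans-fused oxepane/cyclohexanone; the Z enol ether places the side chain equatorial and K2CO3/MeOH secures this epimer while removing the secondary silyl ether.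

Step 12
Reactants: 24 bicyclic hydroxy ketone
Product: 25 (3R,5aR,6R,7S,9aR)-6-{2-[(3S,6R)-3-[(tert-butyldimethylsilyl)oxy]-2,6-dimethyl-6-(4-methylpent-3-en-1-yl)cyclohex-1-en-1-yl]ethyl}-2,2,5a,7-tetramethyldecahydro-1-benzoxepine-3,7-diol
Conditions: MeMgBr (5 equiv), CeCl3, THF, −78 → 0 °C
Reagents that add atoms: methylmagnesium bromide, C[Mg]Br
Why: Carbonyl addition from the equatorial direction, because the axial trajectory is blocked by the 1,3-related axial angular methyl group, gives the axial tertiary alcohol with equatorial methyl (7S).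

Step 13
Reactants: 25 silyl-protected triol
Product: 26 (3R,5aR,6R,7S,9aR)-6-{2-[(3S,6R)-3-hydroxy-2,6-dimethyl-6-(4-methylpent-3-en-1-yl)cyclohex-1-en-1-yl]ethyl}-2,2,5a,7-tetramethyldecahydro-1-benzoxepine-3,7-diol (CNP0266779.2)
Conditions: Bu4NF, THF, rt
Reagents that add atoms: none
Why: Fluoride desilylation of the allylic silyl ether releases the last hydroxyl without touching any stereocentre.

**Compound list**
1 | 3-methylcyclohex-2-en-1-one | CC1=CC(=O)CCC1 | starting material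
2 | 5-bromo-2-methylpent-2-ene | CC(C)=CCCBr | starting material
3 | (4-methylpent-3-en-1-yl)magnesium bromide | CC(C)=CCC[Mg]Br | intermediate
4 | bromomagnesium (3S)-3-methyl-3-(4-methylpent-3-en-1-yl)cyclohex-1-en-1-olate | CC(C)=CCC[C@]1(C)CCCC(O[Mg]Br)=C1 | intermediate
5 | (3S)-2-[(dimethylamino)methyl]-3-methyl-3-(4-methylpent-3-en-1-yl)cyclohexan-1-one (C-2 epimers) | CC(C)=CCC[C@]1(C)CCCC(=O)C1CN(C)C | intermediate
6 | (3R,6S)-6-(anilinooxy)-2-[(dimethylamino)methyl]-3-methyl-3-(4-methylpent-3-en-1-yl)cyclohexan-1-one | CC(C)=CCC[C@]1(C)CC[C@H](ONc2ccccc2)C(=O)C1CN(C)C | intermediate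
7 | (3R,6S)-2-[(dimethylamino)methyl]-6-hydroxy-3-methyl-3-(4-methylpent-3-en-1-yl)cyclohexan-1-one | CC(C)=CCC[C@]1(C)CC[C@H](O)C(=O)C1CN(C)C | intermediate
8 | (3R,6S)-6-[(tert-butyldimethylsilyl)oxy]-2-[(dimethylamino)methyl]-3-methyl-3-(4-methylpent-3-en-1-yl)cyclohexan-1-one | CC(C)=CCC[C@]1(C)CC[C@H](O[Si](C)(C)C(C)(C)C)C(=O)C1CN(C)C | intermediate
9 | N-methyl ammonium iodide of 8 | CC(C)=CCC[C@]1(C)CC[C@H](O[Si](C)(C)C(C)(C)C)C(=O)C1C[N+](C)(C)C.[I-] | intermediate
10 | (3R,6S)-6-[(tert-butyldimethylsilyl)oxy]-3-methyl-2-methylidene-3-(4-methylpent-3-en-1-yl)cyclohexan-1-one | CC(C)=CCC[C@]1(C)CC[C@H](O[Si](C)(C)C(C)(C)C)C(=O)C1=C | intermediate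
11 | (3R,6S)-6-[(tert-butyldimethylsilyl)oxy]-1,3-dimethyl-2-methylidene-3-(4-methylpent-3-en-1-yl)cyclohexan-1-ol (C-1 epimers) | CC(C)=CCC[C@]1(C)CC[C@H](O[Si](C)(C)C(C)(C)C)C(C)(O)C1=C | intermediate
12 | tert-butyl{[(1S,4R)-3-(bromomethyl)-2,4-dimethyl-4-(4-methylpent-3-en-1-yl)cyclohex-2-en-1-yl]oxy}dimethylsilane | CC(C)=CCC[C@]1(C)CC[C@H](O[Si](C)(C)C(C)(C)C)C(C)=C1CBr | intermediate
13 | N-acetylmorpholine | CC(=O)N1CCOCC1 | starting material
14 | geranyl bromide, (2E)-1-bromo-3,7-dimethylocta-2,6-diene | CC(C)=CCC/C(C)=C/CBr | starting material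
15 | lithium enolate of N-acetylmorpholine | [Li]OC(=C)N1CCOCC1 | intermediate
16 | (4E)-5,9-dimethyl-1-(morpholin-4-yl)deca-4,8-dien-1-one | CC(C)=CCC/C(C)=C/CCC(=O)N1CCOCC1 | intermediate
17 | 3-[(2R,3R)-3-{2-[(2R)-3,3-dimethyloxiran-2-yl]ethyl}-3-methyloxiran-2-yl]-1-(morpholin-4-yl)propan-1-one | O=C(CC[C@H]1O[C@]1(C)CC[C@H]1OC1(C)C)N1CCOCC1 | intermediate
18 | lithium hemiaminal from 17 and PhMe2SiLi | [Li]OC(CC[C@H]1O[C@]1(C)CC[C@H]1OC1(C)C)(N1CCOCC1)[Si](C)(C)c1ccccc1 | intermediate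
19 | 1-[dimethyl(phenyl)silyl]-3-[(2R,3R)-3-{2-[(2R)-3,3-dimethyloxiran-2-yl]ethyl}-3-methyloxiran-2-yl]propan-1-one | O=C(CC[C@H]1O[C@]1(C)CC[C@H]1OC1(C)C)[Si](C)(C)c1ccccc1 | intermediate
20 | lithium alkoxide of the vinyl adduct of 19 (α-silyl allylic alkoxide) | [Li]OC(C=C)(CC[C@H]1O[C@]1(C)CC[C@H]1OC1(C)C)[Si](C)(C)c1ccccc1 | intermediate
21 | (Z)-siloxyallyllithium from Brook rearrangement of 20 | [Li]C/C=C(\O[Si](C)(C)c1ccccc1)CC[C@H]1O[C@]1(C)CC[C@H]1OC1(C)C | intermediate
22 | (Z)-dimethylphenylsilyl enol ether joining both halves (name in step 10) | CC(C)=CCC[C@]1(C)CC[C@H](O[Si](C)(C)C(C)(C)C)C(C)=C1CC/C=C(\O[Si](C)(C)c1ccccc1)CC[C@H]1O[C@]1(C)CC[C@H]1OC1(C)C | intermediate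
23 | 3-O-trimethylsilyl ether of 24 | CC(C)=CCC[C@]1(C)CC[C@H](O[Si](C)(C)C(C)(C)C)C(C)=C1CC[C@@H]1[C@@]2(C)CC[C@@H](O[Si](C)(C)C)C(C)(C)O[C@@H]2CCC1=O | intermediate
24 | (3R,5aR,6R,9aR)-6-{2-[(3S,6R)-3-[(tert-butyldimethylsilyl)oxy]-2,6-dimethyl-6-(4-methylpent-3-en-1-yl)cyclohex-1-en-1-yl]ethyl}-3-hydroxy-2,2,5a-trimethyloctahydro-1-benzoxepin-7(2H)-one | CC(C)=CCC[C@]1(C)CC[C@H](O[Si](C)(C)C(C)(C)C)C(C)=C1CC[C@@H]1[C@@]2(C)CC[C@@H](O)C(C)(C)O[C@@H]2CCC1=O | intermediate
25 | 3′-O-TBS ether of the target (name in step 12) | CC(C)=CCC[C@]1(C)CC[C@H](O[Si](C)(C)C(C)(C)C)C(C)=C1CC[C@@H]1[C@@]2(C)CC[C@@H](O)C(C)(C)O[C@@H]2CC[C@]1(C)O | intermediate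
26 | (3R,5aR,6R,7S,9aR)-6-{2-[(3S,6R)-3-hydroxy-2,6-dimethyl-6-(4-methylpent-3-en-1-yl)cyclohex-1-en-1-yl]ethyl}-2,2,5a,7-tetramethyldecahydro-1-benzoxepine-3,7-diol | CC(C)=CCC[C@]1(C)CC[C@H](O)C(C)=C1CC[C@@H]1[C@@]2(C)CC[C@@H](O)C(C)(C)O[C@@H]2CC[C@]1(C)O | target

**Step count and risks**

Total: 13 steps. Longest linear sequence: 10 steps (steps 1–6, then 10–13); steps 7–9 form the three-step side branch.

Most likely to fail, first: step 10. The siloxyallyl anion may alkylate at its α-carbon, open the nearby epoxide intramolecularly, or react sluggishly with the hindered allylic bromide. The fallback sets out from 12 and 17 and returns at 22, building the same enol ether by normal-polarity olefin chemistry. Bromide 12 is allylated with CH2=CHMgBr/CuI to tert-butyl{[(1S,4R)-2,4-dimethyl-4-(4-methylpent-3-en-1-yl)-3-(prop-2-en-1-yl)cyclohex-2-en-1-yl]oxy}dimethylsilane F1. Amide 17 is converted with CH2=CHMgBr into the vinyl ketone 5-[(2R,3R)-3-{2-[(2R)-3,3-dimethyloxiran-2-yl]ethyl}-3-methyloxiran-2-yl]pent-1-en-3-one F2. Cross-metathesis of the two with second-generation Grubbs catalyst gives the (2E)-hex-2-en-4-one that carries the cyclohexenyl group at C-1 and the bis-epoxide at C-6, F3. RhCl(PPh3)3-catalysed 1,4-hydrosilylation of this enone with PhMe2SiH then gives the Z silyl enol ether 22 regiospecifically.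

Second: step 11. The internal, substituted enol ether is a more hindered terminator than usual, and the allylic silyl ether and the two alkenes of the cyclohexene half may ionise or intercept cations under Me3SiOTf. The fallback sets out from 19 and returns at 23; it runs the cascade before the halves are joined. Anion 21, made from 19 as in step 10, is quenched with PhSSPh instead of 12 to give {[(2Z)-5-[(2R,3R)-3-{2-[(2R)-3,3-dimethyloxiran-2-yl]ethyl}-3-methyloxiran-2-yl]-1-(phenylsulfanyl)pent-2-en-3-yl]oxy}dimethyl(phenyl)silane F4. The same Me3SiOTf cascade, now without the cyclohexene half, gives (3R,5aR,6R,9aR)-2,2,5a-trimethyl-6-[(phenylsulfanyl)methyl]-3-[(trimethylsilyl)oxy]octahydro-1-benzoxepin-7(2H)-one F5. Oxidation with mCPBA (1 equiv, −78 °C) gives the corresponding 6-[(phenylsulfinyl)methyl] ketone F6, and warming in toluene eliminates it to (3R,5aR,9aR)-2,2,5a-trimethyl-6-methylidene-3-[(trimethylsilyl)oxy]octahydro-1-benzoxepin-7(2H)-one F7. Radical conjugate addition of bromide 12 to this exocyclic enone ((Me3Si)3SiH, AIBN, benzene, 80 °C; the allyl radical reacts at its primary terminus) forms the same linker bond and gives 23, which continues through the methanolysis of step 11.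

Third: step 2. The ketone is flanked by a branched carbon and carries a basic amine, so enamine formation may be slow or the Mannich base may eliminate. The fallback sets out from 1 and 2 (through enolate 4) and returns at 8, with the aminoxylation moved to an unbranched ketone. Enolate 4 is simply protonated to (3S)-3-methyl-3-(4-methylpent-3-en-1-yl)cyclohexan-1-one F8. D-Proline/PhNO gives (2S,5R)-2-(anilinooxy)-5-methyl-5-(4-methylpent-3-en-1-yl)cyclohexan-1-one F9, and CuSO4·5H2O/MeOH gives (2S,5R)-2-hydroxy-5-methyl-5-(4-methylpent-3-en-1-yl)cyclohexan-1-one F10. TBSOTf/2,6-lutidine gives (2S,5R)-2-[(tert-butyldimethylsilyl)oxy]-5-methyl-5-(4-methylpent-3-en-1-yl)cyclohexan-1-one F11. Kinetic deprotonation with LiN(iPr)2 at the CH2 rather than the silyloxy-bearing CH gives lithium (3R,6S)-6-[(tert-butyldimethylsilyl)oxy]-3-methyl-3-(4-methylpent-3-en-1-yl)cyclohex-1-en-1-olate F12, which is trapped with Eschenmoser's salt to give 8.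

**Further compounds**
F1 | step 10 | tert-butyl{[(1S,4R)-2,4-dimethyl-4-(4-methylpent-3-en-1-yl)-3-(prop-2-en-1-yl)cyclohex-2-en-1-yl]oxy}dimethylsilane | CC(C)=CCC[C@]1(C)CC[C@H](O[Si](C)(C)C(C)(C)C)C(C)=C1CC=C
F2 | step 10 | 5-[(2R,3R)-3-{2-[(2R)-3,3-dimethyloxiran-2-yl]ethyl}-3-methyloxiran-2-yl]pent-1-en-3-one | C=CC(=O)CC[C@H]1O[C@]1(C)CC[C@H]1OC1(C)C
F3 | step 10 | (2E)-1-[(3S,6R)-3-[(tert-butyldimethylsilyl)oxy]-2,6-dimethyl-6-(4-methylpent-3-en-1-yl)cyclohex-1-en-1-yl]-6-[(2R,3R)-3-{2-[(2R)-3,3-dimethyloxiran-2-yl]ethyl}-3-methyloxiran-2-yl]hex-2-en-4-one | CC(C)=CCC[C@]1(C)CC[C@H](O[Si](C)(C)C(C)(C)C)C(C)=C1C/C=C/C(=O)CC[C@H]1O[C@]1(C)CC[C@H]1OC1(C)C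
F4 | step 11 | {[(2Z)-5-[(2R,3R)-3-{2-[(2R)-3,3-dimethyloxiran-2-yl]ethyl}-3-methyloxiran-2-yl]-1-(phenylsulfanyl)pent-2-en-3-yl]oxy}dimethyl(phenyl)silane | c1ccccc1SC/C=C(\O[Si](C)(C)c1ccccc1)CC[C@H]1O[C@]1(C)CC[C@H]1OC1(C)C
F5 | step 11 | (3R,5aR,6R,9aR)-2,2,5a-trimethyl-6-[(phenylsulfanyl)methyl]-3-[(trimethylsilyl)oxy]octahydro-1-benzoxepin-7(2H)-one | c1ccccc1SC[C@@H]1[C@@]2(C)CC[C@@H](O[Si](C)(C)C)C(C)(C)O[C@@H]2CCC1=O
F6 | step 11 | (3R,5aR,6R,9aR)-2,2,5a-trimethyl-6-[(phenylsulfinyl)methyl]-3-[(trimethylsilyl)oxy]octahydro-1-benzoxepin-7(2H)-one | O=S(C[C@@H]1[C@@]2(C)CC[C@@H](O[Si](C)(C)C)C(C)(C)O[C@@H]2CCC1=O)c1ccccc1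
F7 | step 11 | (3R,5aR,9aR)-2,2,5a-trimethyl-6-methylidene-3-[(trimethylsilyl)oxy]octahydro-1-benzoxepin-7(2H)-one | C=C1[C@@]2(C)CC[C@@H](O[Si](C)(C)C)C(C)(C)O[C@@H]2CCC1=O
F8 | step 2 | (3S)-3-methyl-3-(4-methylpent-3-en-1-yl)cyclohexan-1-one | CC(C)=CCC[C@]1(C)CCCC(=O)C1
F9 | step 2 | (2S,5R)-2-(anilinooxy)-5-methyl-5-(4-methylpent-3-en-1-yl)cyclohexan-1-one | CC(C)=CCC[C@]1(C)CC[C@H](ONc2ccccc2)C(=O)C1
F10 | step 2 | (2S,5R)-2-hydroxy-5-methyl-5-(4-methylpent-3-en-1-yl)cyclohexan-1-one | CC(C)=CCC[C@]1(C)CC[C@H](O)C(=O)C1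
F11 | step 2 | (2S,5R)-2-[(tert-butyldimethylsilyl)oxy]-5-methyl-5-(4-methylpent-3-en-1-yl)cyclohexan-1-one | CC(C)=CCC[C@]1(C)CC[C@H](O[Si](C)(C)C(C)(C)C)C(=O)C1
F12 | step 2 | lithium (3R,6S)-6-[(tert-butyldimethylsilyl)oxy]-3-methyl-3-(4-methylpent-3-en-1-yl)cyclohex-1-en-1-olate | CC(C)=CCC[C@]1(C)CC[C@H](O[Si](C)(C)C(C)(C)C)C(O[Li])=C1
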